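**Assumption (one line):** the SMILES is read as ring B–CH(OH)–(CH2)13–ring A (a 22-membered ring) with an (R)-carbinol; compounds 1, 2, 4, 5, 8 and both enantiomers of DAIB are taken as commercial. Chain numbering: C1 = carbinol carbon, C2–C14 run toward ring A.

## Retrosynthetic overview

1. Gravicycle ⇐ debenzylation and C2=C3 saturation of the 22-membered (R,E)-allylic alcohol 12.
2. 12 ⇐ key step: one-pot alkyne hydroboration / B→Zn exchange / amino-alcohol-catalysed enantioselective alkenylzinc addition to the aryl aldehyde (ynal 11). This closes the only new ring at C1–C2 and sets the only stereocentre in the same operation, so there is no RCM, no macro-Ullmann and no ketone reduction.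
3. 11 ⇐ Ullmann diaryl ether union of the hindered phenol 9 (ring B) with aryl bromide 7 (ring A plus C2–C14).
4. 7 ⇐ I-selective B-alkyl Suzuki of 3 with enyne 6; 9 ⇐ para-selective mono-debenzylation of 8.
5. Ring order: both arenes are purchased; the macrocycle is the only ring formed (step 7).

## Route

**Step 1**
Reactants: 1 (3-bromo-5-iodophenol), 2 (benzyl bromide)
Product: 3, 1-(benzyloxy)-3-bromo-5-iodobenzene
Conditions: BnBr, K2CO3, DMF, rt
Reagents that add atoms: benzyl bromide, BrCc1ccccc1
Why: Williamson etherification of an unhindered phenoxide with a reactive benzylic halide; no competing sites.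

**Step 2**
Reactants: 5 (ethynyltriisopropylsilane), 4 (11-bromoundec-1-ene)
Product: 6, triisopropyl(tridec-12-en-1-yn-1-yl)silane
Conditions: 5, n-BuLi, THF, −78 → 0 °C; then 4, DMPU, 0 °C → 40 °C
Reagents that add atoms: none beyond 4 and 5
Why: SN2 alkylation of a lithium acetylide with a primary bromide in a dipolar co-solvent; this delivers C2–C14 (13 carbons) with the alkyne masked as the base-stable TIPS derivative.

**Step 3**
Reactants: 6, 3
Product: 7, 1-(benzyloxy)-3-bromo-5-[13-(triisopropylsilyl)tridec-12-yn-1-yl]benzene
Conditions: 6, 9-BBN, THF, 0 °C → rt; then 3, Pd(dppf)Cl2 (5 mol %), aq K3PO4, DMF, rt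
Reagents that add atoms: none (9-BBN supplies only H)
Why: anti-Markovnikov hydroboration of the terminal alkene (the TIPS-alkyne is inert to 9-BBN) followed by B-alkyl Suzuki–Miyaura coupling; at rt oxidative addition occurs at C–I only, so the C–Br is kept for step 5.

**Step 4**
Reactants: 8 (3,4,5-tris(benzyloxy)benzaldehyde)
Product: 9, 3,5-bis(benzyloxy)-4-hydroxybenzaldehyde
Conditions: EtSNa (1.2 equiv), DMF, 0 °C → 50 °C; then aq HCl work-up
Reagents that add atoms: none
Why: nucleophilic (SN2) O-debenzylation by thiolate. The 4-OBn is twisted out of plane and releases the most stabilised phenoxide (para to CHO), as in the 3,4,5-trimethoxybenzaldehyde → syringaldehyde type of dealkylation; the phenoxide formed then deactivates the ring toward a second cleavage.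

**Step 5**
Reactants: 7, 9
Product: 10, 3,5-bis(benzyloxy)-4-{3-(benzyloxy)-5-[13-(triisopropylsilyl)tridec-12-yn-1-yl]phenoxy}benzaldehyde
Conditions: CuI (20 mol %), picolinic acid (40 mol %), K3PO4, DMSO, 105 °C
Reagents that add atoms: none
Why: Ullmann-type Cu-catalysed diaryl ether synthesis under conditions developed for ortho,ortho-disubstituted phenols; the aryl bromide is unhindered, and the non-enolisable aldehyde, the benzyl ethers and the TIPS-alkyne tolerate phosphate base.

**Step 6**
Reactants: 10
Product: 11, 3,5-bis(benzyloxy)-4-[3-(benzyloxy)-5-(tridec-12-yn-1-yl)phenoxy]benzaldehyde (the ynal)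
Conditions: TBAF, THF, 0 °C → rt
Reagents that add atoms: none
Why: fluoride-mediated C(sp)–Si cleavage; the aryl aldehyde, benzyl ethers and diaryl ether are inert.

**Step 7 (key step)**
Reactants: 11
Product: 12, (R,E)-tri-O-benzyl-2,3-didehydrogravicycle: the 22-membered meta,para-cyclophane in which ring B C-1 bears the (R)-CH(OH), linked through an E-CH=CH and eleven CH2 to ring A, with all three phenols as benzyl ethers
Conditions: Cy2BH (1.1 equiv), hexane–toluene, 0 °C → rt, 1 h; then syringe-pump addition (6 h) into Et2Zn (1.5 equiv), (2R)-(+)-DAIB (10 mol %), toluene–hexane, 0 °C, final ≈ 2 mM; aq NH4Cl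
Reagents that add atoms: none (borane supplies H; B and Zn are lost)
Why: Oppolzer-type asymmetric macrocyclisation of an ω-alkynal. Syn-hydroboration of the terminal alkyne is faster than aldehyde reduction and gives the (E)-alkenylborane; B→Zn exchange gives an alkenyl(ethyl)zinc that transfers its alkenyl group to the ArCHO only through the ligand-accelerated DAIB–Zn chelate, with slow addition acting as pseudo-high dilution. (2R)-DAIB directs attack to the Re face (mirror image of the (2S)-DAIB / Si-face / (S) Noyori model), giving the (R)-carbinol. This assumes alkenyl transfer follows the same facial sense as alkyl transfer; the configuration should be checked (Mosher) and the ligand enantiomer swapped if needed.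

**Step 8**
Reactants: 12
Product: 13, (R)-tri-O-benzylgravicycle (saturated macrocycle)
Conditions: TsNHNH2 (excess), NaOAc, DME–H2O, 85 °C
Reagents that add atoms: none
Why: diimide reduction, a concerted syn transfer of H2 to the isolated E-alkene; with no metal surface or π-allyl pathway there is no allylic/benzylic C–O hydrogenolysis or isomerisation to the ketone, and the stereocentre is untouched (still R, since Ar > CH2).

**Step 9**
Reactants: 13
Product: 14, gravicycle, (R)
Conditions: H2 (1 atm), 10 % Pd/C, EtOAc–EtOH, rt, stopped at 3 equiv uptake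
Reagents that add atoms: none
Why: catalytic hydrogenolysis of three aryl benzyl ethers; under neutral, acid-free conditions the secondary benzylic alcohol (no para-OH/OMe donor) is cleaved much more slowly than ArO–Bn, so the stereocentre is retained.

## Compound list

1 | 3-bromo-5-iodophenol | Oc1cc(Br)cc(I)c1 | starting material
2 | benzyl bromide | BrCc1ccccc1 | starting material (reagent)
3 | 1-(benzyloxy)-3-bromo-5-iodobenzene | Brc1cc(I)cc(OCc2ccccc2)c1 | intermediate
4 | 11-bromoundec-1-ene | C=CCCCCCCCCCBr | starting material
5 | ethynyltriisopropylsilane | C#C[Si](C(C)C)(C(C)C)C(C)C | starting material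
6 | triisopropyl(tridec-12-en-1-yn-1-yl)silane | C=CCCCCCCCCCC#C[Si](C(C)C)(C(C)C)C(C)C | intermediate
7 | 1-(benzyloxy)-3-bromo-5-[13-(triisopropylsilyl)tridec-12-yn-1-yl]benzene | Brc1cc(OCc2ccccc2)cc(CCCCCCCCCCCC#C[Si](C(C)C)(C(C)C)C(C)C)c1 | intermediate
8 | 3,4,5-tris(benzyloxy)benzaldehyde | O=Cc1cc(OCc2ccccc2)c(OCc2ccccc2)c(OCc2ccccc2)c1 | starting material
9 | 3,5-bis(benzyloxy)-4-hydroxybenzaldehyde | O=Cc1cc(OCc2ccccc2)c(O)c(OCc2ccccc2)c1 | intermediate
10 | 3,5-bis(benzyloxy)-4-{3-(benzyloxy)-5-[13-(triisopropylsilyl)tridec-12-yn-1-yl]phenoxy}benzaldehyde | O=Cc1cc(OCc2ccccc2)c(Oc2cc(OCc3ccccc3)cc(CCCCCCCCCCCC#C[Si](C(C)C)(C(C)C)C(C)C)c2)c(OCc2ccccc2)c1 | intermediate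
11 | 3,5-bis(benzyloxy)-4-[3-(benzyloxy)-5-(tridec-12-yn-1-yl)phenoxy]benzaldehyde | O=Cc1cc(OCc2ccccc2)c(Oc2cc(OCc3ccccc3)cc(CCCCCCCCCCCC#C)c2)c(OCc2ccccc2)c1 | intermediate
12 | (R,E)-tri-O-benzyl-2,3-didehydrogravicycle | c1ccccc1COc1cc2cc(c1)Oc1c(OCc3ccccc3)cc(cc1OCc1ccccc1)[C@H](O)/C=C/CCCCCCCCCCC2 | intermediate
13 | (R)-tri-O-benzylgravicycle | c1ccccc1COc1cc2cc(c1)Oc1c(OCc3ccccc3)cc(cc1OCc1ccccc1)[C@H](O)CCCCCCCCCCCCC2 | intermediate
14 | gravicycle, (R) | Oc1cc2cc(c1)Oc1c(O)cc(cc1O)[C@H](O)CCCCCCCCCCCCC2 | target

## Summary

Total steps: 9. Longest linear sequence: 7 (steps 1 → 3 → 5 → 6 → 7 → 8 → 9).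

Three steps most likely to fail, each with a fallback that changes the approach:

- **Step 7 (asymmetric macrocyclisation).** Risks: oligomerisation, competing ethyl transfer, aldehyde reduction by Cy2BH, or eroded ee in a 22-membered aryl-aldehyde case (the precedent is for smaller rings and aliphatic aldehydes). Fallback: separate ring closure from stereocontrol. Set the carbinol intermolecularly by the same DAIB/alkenylzinc addition, using a short ω-alkenyl alkyne and a ring-B aldehyde, and close the macrocycle mid-chain by RCM followed by diimide reduction. Alternatively, if cyclisation works but ee is poor, oxidise 12 to the macrocyclic enone (MnO2) and reduce with CBS.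
- **Step 5 (Ullmann coupling of a di-ortho-substituted, electron-poor phenol).** Risk: sluggish C–O coupling or aldehyde degradation at 105 °C. Fallback: reverse the polarity. Couple the ring-A phenol (3-(benzyloxy)-5-alkylphenol) with 4-bromo-3,5-bis(benzyloxy)benzaldehyde (from 4-bromo-3,5-dimethoxybenzaldehyde by BBr3 then BnBr) under Pd/tBuXPhos C–O coupling, so the hindered partner becomes the activated electrophile.
- **Step 4 (para-selective mono-debenzylation).** Risk: incomplete regioselectivity or over-dealkylation. Fallback: build 9 by protecting-group ordering instead of selective cleavage. From methyl gallate: selective 4-O-MOM protection of the most acidic phenol, 3,5-di-O-benzylation, MOM removal, then DIBAL/MnO2 to the aldehyde.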